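**Retrosynthetic overview**
1. All six stereocentres sit in cis, contra-thermodynamic relationships, so each is set kinetically and the most labile unit is made last. The target comes, after buffered desilylation, from enantioselective syn-hydrogenation (dearomatisation) of a flat 2-aryl-3-(silyloxymethyl)benzofuran, which gives the (2S,3S)-cis-dihydrobenzofuran.
2. The endo,endo-furofuran comes from reductive deoxygenation (C=O to CH2, no stereocentre touched) of an all-cis 2,6-diaryl bis-lactone.
3. The bis-lactone comes from two auxiliary-controlled anti-aldol reactions on the C2-symmetric succinyl bis-imide. The first (O-silyl vanillin) breaks the symmetry, the second brings in the benzofuran aldehyde, and lactonisation expels both auxiliaries.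
4. The benzofuran aldehyde comes from Larock heteroannulation of 5-iodovanillin with an aryl propargyl alcohol made by Sonogashira coupling.
5. Ring order: benzofuran ring, then the two lactone rings (which become the two tetrahydrofuran rings), then the dihydrofuran ring by dearomatisation.

Assumption: the SMILES is read literally, i.e. a (7S,8S,7'S,8'S) endo,endo furofuran (H-7, H-8, H-8', H-7' all cis) and a (2S,3S) cis-dihydrobenzofuran, not the pinoresinol/trans-phenylcoumaran pattern; the face sense of the Ru–NHC catalyst is extrapolated from 2-arylbenzofurans and the antipodal ligand is used if it proves opposite.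

**Step 1**
Reactants: 1 vanillin
Product: 2 4-(tert-butyldimethylsilyloxy)-3-methoxybenzaldehyde
Conditions: TBSCl, imidazole, DMF, 23 °C
Reagents that add atoms: tert-butyldimethylsilyl chloride, CC(C)(C)[Si](C)(C)Cl
Why: Standard phenol silylation; the silyl ether keeps the later p-oxybenzyl C–O bonds from opening to quinone methides.

**Step 2**
Reactants: 3 4-iodo-2-methoxyphenol; 4 prop-2-yn-1-ol
Product: 5 4-(3-hydroxyprop-1-yn-1-yl)-2-methoxyphenol
Conditions: PdCl2(PPh3)2 (2 mol %), CuI (4 mol %), Et3N, THF, 23 °C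
Reagents that add atoms: none
Why: Sonogashira coupling of an aryl iodide runs at room temperature and tolerates the free phenol and alcohol.

**Step 3**
Reactants: 5 4-(3-hydroxyprop-1-yn-1-yl)-2-methoxyphenol; 6 5-iodovanillin
Product: 7 2-(4-hydroxy-3-methoxyphenyl)-3-(hydroxymethyl)-7-methoxybenzofuran-5-carbaldehyde
Conditions: Pd(OAc)2 (5 mol %), LiCl, Na2CO3, DMF, 100 °C
Reagents that add atoms: none
Why: Larock heteroannulation, in which the arylpalladium iodide adds syn to the aryl/alkyl alkyne with the new C–C bond at the CH2OH-bearing carbon and Pd on the aryl-bearing carbon (the usual sense for aryl/alkyl alkynes), and C–O reductive elimination then places the aryl group at C-2, the electron-poor iodophenol being the favourable case.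

**Step 4**
Reactants: 7 2-(4-hydroxy-3-methoxyphenyl)-3-(hydroxymethyl)-7-methoxybenzofuran-5-carbaldehyde
Product: 8 2-[4-(tert-butyldimethylsilyloxy)-3-methoxyphenyl]-3-[(tert-butyldimethylsilyloxy)methyl]-7-methoxybenzofuran-5-carbaldehyde
Conditions: TBSCl (2.5 equiv), imidazole, DMF, 23 °C
Reagents that add atoms: tert-butyldimethylsilyl chloride, CC(C)(C)[Si](C)(C)Cl
Why: Double silylation after the hot basic annulation avoids loss of an aryl silyl ether there and masks the ionisable benzofuranylmethanol.

**Step 5**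
Reactants: 9 (S)-4-benzyl-1,3-oxazolidin-2-one; 10 succinyl chloride
Product: 12 1,4-bis[(4S)-4-benzyl-2-oxo-1,3-oxazolidin-3-yl]butane-1,4-dione (C2-symmetric succinyl bis-imide), via lithium oxazolidinide 11 (not isolated)
Conditions: 9 (2 equiv), n-BuLi, THF, −78 °C; then 10 (1 equiv), −78 → 0 °C
Reagents that add atoms: none
Why: N-acylation of the lithiated auxiliary with a diacid chloride gives the bis-imide with two homotopic CH2 arms.

**Step 6**
Reactants: 12 succinyl bis-imide; 2 4-(tert-butyldimethylsilyloxy)-3-methoxybenzaldehyde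
Product: 13 mono anti-aldol silyl ether: (2R)-1,4-bis[(4S)-4-benzyl-2-oxooxazolidin-3-yl]-2-{(S)-[4-(tert-butyldimethylsilyloxy)-3-methoxyphenyl](trimethylsilyloxy)methyl}butane-1,4-dione
Conditions: 12 (2 equiv, excess recovered), MgCl2 (20 mol %), Et3N, TMSCl, EtOAc, 23 °C
Reagents that add atoms: chlorotrimethylsilane, C[Si](C)(C)Cl
Why: Magnesium-halide-catalysed Evans anti-aldol (soft enolisation with silyl trapping), where the chelated Z-enolate is attacked on the face away from the benzyl group to set the backbone centre (R at this stage, S in the target) and the anti carbinol centre (S), and the excess of 12 restricts reaction to one of the two equivalent arms so that the C2 symmetry is broken here.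

**Step 7**
Reactants: 13 mono anti-aldol silyl ether; 8 bis-silylated benzofuran aldehyde
Product: 16 all-cis bis-lactone (1R,2S,5R,6S)-2-[4-(tert-butyldimethylsilyloxy)-3-methoxyphenyl]-6-{2-[4-(tert-butyldimethylsilyloxy)-3-methoxyphenyl]-3-[(tert-butyldimethylsilyloxy)methyl]-7-methoxybenzofuran-5-yl}-3,7-dioxabicyclo[3.3.0]octane-4,8-dione (both aryl groups endo), via bis-TMS ether 14 (not isolated), via diol 15 (not isolated)
Conditions: 13 (1.3 equiv), MgCl2 (20 mol %), Et3N, TMSCl, EtOAc, 23 °C; then PPTS, MeOH, 0 °C; then DMAP (cat.), CH2Cl2, 23 °C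
Reagents that add atoms: none
Why: A second Evans anti-aldol on the remaining CH2 arm is steered by that arm's own (S)-auxiliary to the like-configured (2R,3R) backbone with both carbinols S, after which mild methanolysis frees the carbinols and each acylates on its 1,4-related imide (5-exo-trig lactonisation) with retention everywhere and release of the auxiliary.

**Step 8**
Reactants: 16 all-cis bis-lactone
Product: 18 (1S,2S,5S,6S)-2-[4-(tert-butyldimethylsilyloxy)-3-methoxyphenyl]-6-{2-[4-(tert-butyldimethylsilyloxy)-3-methoxyphenyl]-3-[(tert-butyldimethylsilyloxy)methyl]-7-methoxybenzofuran-5-yl}-3,7-dioxabicyclo[3.3.0]octane (endo,endo-furofuran), via bis-lactol 17 (not isolated)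
Conditions: i-Bu2AlH (2.4 equiv), CH2Cl2, −78 °C; then Et3SiH (10 equiv), BF3·OEt2, −78 → −45 °C
Reagents that add atoms: none
Why: Lactone to lactol to cyclic ether reductive deoxygenation, in which the oxocarbenium ions form at the non-benzylic C-4 and C-8 so no stereocentre is touched, and the low temperature keeps BF3 from ionising the endo benzylic C–O bonds or the benzofuranylmethyl silyl ether.

**Step 9**
Reactants: 18 endo,endo-furofuran carrying the benzofuran
Product: 19 tris(tert-butyldimethylsilyl) ether of the target with the (2S,3S)-cis-2,3-dihydrobenzofuran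
Conditions: [Ru(cod)(2-methylallyl)2] (10 mol %), 1,3-bis[(R)-1-(naphthalen-1-yl)ethyl]-4,5-dihydroimidazolium tetrafluoroborate (20 mol %), KOtBu (25 mol %), catalyst pre-formed, toluene/n-hexane, H2 (100 bar), 40 °C
Reagents that add atoms: none
Why: Proposed new method: enantioselective dearomative hydrogenation of a 2-aryl-3-(silyloxymethyl)benzofuran, the closest known reaction type being the Ru–NHC-catalysed asymmetric hydrogenation of 2-aryl- and 2-alkylbenzofurans and of disubstituted furans; the furan C2=C3 bond is the least aromatic π-bond present and binds to the Ru hydride, both hydrogens arrive on the same face so the 2,3-relationship must be cis, the chiral NHC pocket selects the face that gives (2S,3S) while the remote furofuran centres have no influence, and the benzene rings, silyl ethers and benzylic ethers are inert to this neutral homogeneous catalyst.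

**Step 10**
Reactants: 19 tris-silyl ether of the target
Product: 20 target CNP0303197.1
Conditions: TBAF/AcOH (1:1, 4 equiv), THF, 0 → 23 °C
Reagents that add atoms: none
Why: Fluoride desilylation buffered with acetic acid leaves neither free phenoxide nor strong acid, so neither the cis-2-aryldihydrobenzofuran nor the endo benzylic ethers can open to a quinone methide and epimerise.

**Compound list**
1 | vanillin | COc1cc(C=O)ccc1O | starting material
2 | 4-(tert-butyldimethylsilyloxy)-3-methoxybenzaldehyde | COc1cc(C=O)ccc1O[Si](C)(C)C(C)(C)C | intermediate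
3 | 4-iodo-2-methoxyphenol | COc1cc(I)ccc1O | starting material
4 | prop-2-yn-1-ol | C#CCO | starting material
5 | 4-(3-hydroxyprop-1-yn-1-yl)-2-methoxyphenol | COc1cc(C#CCO)ccc1O | intermediate
6 | 5-iodovanillin (4-hydroxy-3-iodo-5-methoxybenzaldehyde) | COc1cc(C=O)cc(I)c1O | starting material
7 | 2-(4-hydroxy-3-methoxyphenyl)-3-(hydroxymethyl)-7-methoxybenzofuran-5-carbaldehyde | COc1cc(C=O)cc2c(CO)c(-c3ccc(O)c(OC)c3)oc12 | intermediate
8 | bis-TBS ether of 7 | COc1cc(C=O)cc2c(CO[Si](C)(C)C(C)(C)C)c(-c3ccc(O[Si](C)(C)C(C)(C)C)c(OC)c3)oc12 | intermediate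
9 | (S)-4-benzyl-1,3-oxazolidin-2-one | O=C1N[C@@H](Cc2ccccc2)CO1 | starting material
10 | succinyl chloride | O=C(Cl)CCC(=O)Cl | starting material
11 | lithium (S)-4-benzyl-2-oxooxazolidin-3-ide | [Li+].O=C1[N-][C@@H](Cc2ccccc2)CO1 | intermediate (not isolated)
12 | 1,4-bis[(4S)-4-benzyl-2-oxo-1,3-oxazolidin-3-yl]butane-1,4-dione | O=C(CCC(=O)N1[C@@H](Cc2ccccc2)COC1=O)N1[C@@H](Cc2ccccc2)COC1=O | intermediate
13 | mono anti-aldol TMS ether, backbone C-2 R, carbinol S | COc1cc(ccc1O[Si](C)(C)C(C)(C)C)[C@@H](O[Si](C)(C)C)[C@@H](CC(=O)N1[C@@H](Cc2ccccc2)COC1=O)C(=O)N1[C@@H](Cc2ccccc2)COC1=O | intermediate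
14 | bis anti-aldol bis-TMS ether, backbone (2R,3R), both carbinols S | COc1cc(ccc1O[Si](C)(C)C(C)(C)C)[C@@H](O[Si](C)(C)C)[C@H](C(=O)N1[C@@H](Cc2ccccc2)COC1=O)[C@@H](C(=O)N1[C@@H](Cc2ccccc2)COC1=O)[C@H](O[Si](C)(C)C)c1cc(OC)c2oc(-c3ccc(O[Si](C)(C)C(C)(C)C)c(OC)c3)c(CO[Si](C)(C)C(C)(C)C)c2c1 | intermediate (not isolated)
15 | bis anti-aldol diol, same configuration as 14 | COc1cc(ccc1O[Si](C)(C)C(C)(C)C)[C@@H](O)[C@H](C(=O)N1[C@@H](Cc2ccccc2)COC1=O)[C@@H](C(=O)N1[C@@H](Cc2ccccc2)COC1=O)[C@H](O)c1cc(OC)c2oc(-c3ccc(O[Si](C)(C)C(C)(C)C)c(OC)c3)c(CO[Si](C)(C)C(C)(C)C)c2c1 | intermediate (not isolated)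
16 | (1R,2S,5R,6S) endo,endo-2,6-diaryl-3,7-dioxabicyclo[3.3.0]octane-4,8-dione | COc1cc([C@H]2OC(=O)[C@@H]3[C@H]2C(=O)O[C@@H]3c2cc(OC)c3oc(-c4ccc(O[Si](C)(C)C(C)(C)C)c(OC)c4)c(CO[Si](C)(C)C(C)(C)C)c3c2)ccc1O[Si](C)(C)C(C)(C)C | intermediate
17 | bis-lactol of 16 (present as its diisobutylaluminium alkoxide, anomeric centres undefined) | COc1cc([C@H]2OC(O)[C@@H]3[C@H]2C(O)O[C@@H]3c2cc(OC)c3oc(-c4ccc(O[Si](C)(C)C(C)(C)C)c(OC)c4)c(CO[Si](C)(C)C(C)(C)C)c3c2)ccc1O[Si](C)(C)C(C)(C)C | intermediate (not isolated)
18 | (1S,2S,5S,6S) endo,endo-furofuran with benzofuran, tris-TBS | COc1cc([C@H]2OC[C@@H]3[C@H]2CO[C@@H]3c2cc(OC)c3oc(-c4ccc(O[Si](C)(C)C(C)(C)C)c(OC)c4)c(CO[Si](C)(C)C(C)(C)C)c3c2)ccc1O[Si](C)(C)C(C)(C)C | intermediate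
19 | tris-TBS ether of the target, (2S,3S)-cis-dihydrobenzofuran | COc1cc([C@H]2OC[C@@H]3[C@H]2CO[C@@H]3c2cc(OC)c3c(c2)[C@@H](CO[Si](C)(C)C(C)(C)C)[C@@H](c2ccc(O[Si](C)(C)C(C)(C)C)c(OC)c2)O3)ccc1O[Si](C)(C)C(C)(C)C | intermediate
20 | CNP0303197.1 | COc1cc([C@H]2OC[C@@H]3[C@H]2CO[C@@H]3c2cc(OC)c3c(c2)[C@@H](CO)[C@@H](c2ccc(O)c(OC)c2)O3)ccc1O | target

**Step count**
Total: 10 steps. Longest linear sequence: 7 steps (steps 2, 3, 4, 7, 8, 9, 10, from 3 to 20).

**Steps most likely to fail**

Step 9 is the greatest risk. The C2=C3 bond is tetrasubstituted and flanked by bulky groups, so the chiral Ru–NHC catalyst may be slow or only weakly face-selective.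

The fallback sets out from 18 and comes back at 19. It gives up catalyst control of the face and uses the enantiopure furofuran as an internal resolving element. A smaller achiral catalyst is made from [Ru(cod)(2-methylallyl)2], 1,3-dicyclohexylimidazolium chloride and KOtBu and is run under H2. It still adds hydrogen syn, so only two products can form: 19 and the (2R,3R)-cis-dihydrobenzofuran diastereomer of 19 F4. These are diastereomers, not enantiomers, and are separated by preparative HPLC before step 10.

Step 7 is the second risk. The free diol must close twice to a crowded all-cis bis-lactone, and base-induced epimerisation next to the imide, or retro-aldol, could intervene.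

The fallback sets out from 14, isolated by neutral aqueous work-up, and comes back at 18. It never makes a lactone. LiBH4 in THF/MeOH at 0 °C removes both auxiliaries reductively and gives (2S,3S)-2-{(S)-[4-(tert-butyldimethylsilyloxy)-3-methoxyphenyl](trimethylsilyloxy)methyl}-3-{(S)-[the silylated benzofuran-5-yl](trimethylsilyloxy)methyl}butane-1,4-diol F3. Tf2O with 2,6-lutidine in CH2Cl2 at −78 °C then triflates the two primary alcohols. Each is displaced by the 1,4-related silyl ether oxygen (5-exo-tet, loss of the trimethylsilyl group). Both tetrahydrofuran rings therefore close with retention at the benzylic carbons, and step 8 is bypassed as well.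

Step 3 is the third risk. The annulation with an unhindered aryl/hydroxymethyl alkyne may be low-yielding or give some of the 3-aryl-2-hydroxymethyl regioisomer.

The fallback sets out from 6 and comes back at 7. It makes the C2–aryl bond by cross-coupling instead.
- Annulation of 6 with 3-(triethylsilyl)prop-2-yn-1-ol under the same Pd(OAc)2 conditions puts the bulky silyl group at C-2 without ambiguity, giving 3-(hydroxymethyl)-7-methoxy-2-(triethylsilyl)benzofuran-5-carbaldehyde F1.
- ICl in CH2Cl2 at 0 °C effects ipso-iododesilylation to 3-(hydroxymethyl)-2-iodo-7-methoxybenzofuran-5-carbaldehyde F2.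
- Suzuki–Miyaura coupling with 2-methoxy-4-(4,4,5,5-tetramethyl-1,3,2-dioxaborolan-2-yl)phenol (Pd(PPh3)4, K2CO3, dioxane/H2O, 80 °C) delivers 7.

**Further compounds**
F1 | step 3 | 3-(hydroxymethyl)-7-methoxy-2-(triethylsilyl)benzofuran-5-carbaldehyde | COc1cc(C=O)cc2c(CO)c([Si](CC)(CC)CC)oc12
F2 | step 3 | 3-(hydroxymethyl)-2-iodo-7-methoxybenzofuran-5-carbaldehyde | COc1cc(C=O)cc2c(CO)c(I)oc12
F3 | step 7 | (2S,3S)-2,3-bis[(S)-aryl(trimethylsilyloxy)methyl]butane-1,4-diol (aryl groups as in 14) | COc1cc(ccc1O[Si](C)(C)C(C)(C)C)[C@@H](O[Si](C)(C)C)[C@H](CO)[C@@H](CO)[C@H](O[Si](C)(C)C)c1cc(OC)c2oc(-c3ccc(O[Si](C)(C)C(C)(C)C)c(OC)c3)c(CO[Si](C)(C)C(C)(C)C)c2c1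
F4 | step 9 | (2R,3R)-cis-dihydrobenzofuran diastereomer of 19 | COc1cc([C@H]2OC[C@@H]3[C@H]2CO[C@@H]3c2cc(OC)c3c(c2)[C@H](CO[Si](C)(C)C(C)(C)C)[C@H](c2ccc(O[Si](C)(C)C(C)(C)C)c(OC)c2)O3)ccc1O[Si](C)(C)C(C)(C)C
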